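## Retrosynthetic overview

1. Target 29 ⇐ unveiling of the C9 ketone from an O-alkyl hydroxylamine (last step) and O-acylation of the C8 alcohol of ring alcohol 24; the C5 isobutyrate and the free C4 alcohol are carried from the open-chain stage.
2. 24 ⇐ one intramolecular Barbier (Nozaki–Hiyama–Kishi) allylation of bromomethyl-butenolide aldehyde 22, which forms C7–C8, the ten-membered carbocycle (second ring) and the α-methylene lactone.
3. 22 ⇐ ring-closing metathesis of a 2-(bromomethyl)acrylate of the C6 allylic alcohol (butenolide, first ring); C9–O ⇐ organocatalytic α-oxyamination of the C8 aldehyde.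
4. C5/C6 ⇐ Brown (Z)-γ-alkoxyallylboration of an epoxy aldehyde; C4 ⇐ Sharpless epoxidation then hydride opening; C5 oxygen ⇐ SeO2 oxidation of a prenyl terminus.
5. C8–C10, C1–C5, both ring methyl groups and the C10 stereocentre ⇐ (R)-citronellal.

Assumption: commercial (R)-(+)-citronellal of high ee is used, and the (5S)-imidazolidinone/TEMPO α-oxyamination is taken to follow the usual enamine face-shielding model (giving 9S); C9 is only a temporary stereocentre, erased in step 14.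

Labels: atom labels are germacranolide labels of the target (ring C1–C10; lactone C12(=O)–O–C6; C11=C13H2 on C7; OH and methyl on C4; ester oxygens on C5 and C8; ketone C9; methyl on C10).

## Route

Step 1
Reactants: 1 (R)-citronellal, (3R)-3,7-dimethyloct-6-enal
Product: 2 (6R)-8,8-dimethoxy-2,6-dimethyloct-2-ene
Conditions: HC(OMe)3, MeOH, pyridinium p-toluenesulfonate (cat.), rt
Reagents that add atoms: trimethyl orthoformate, COC(OC)OC
Why: Mild acid-catalysed acetalisation masks the future C8 aldehyde for steps 2–7 without triggering the carbonyl-ene cyclisation of citronellal, and the C10 stereocentre comes unchanged from the chiral pool.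

Step 2
Reactants: 2 (6R)-8,8-dimethoxy-2,6-dimethyloct-2-ene
Product: 4 (2E,6R)-8,8-dimethoxy-2,6-dimethyloct-2-en-1-ol, via enal 3 (not isolated)
Conditions: SeO2 (0.3 equiv), t-BuOOH (anhydrous, decane), CH2Cl2, rt; then NaBH4, MeOH, 0 °C
Reagents that add atoms: tert-butyl hydroperoxide, CC(C)(C)OO (terminal oxygen source); selenium dioxide, O=[Se]=O (oxygen carrier)
Why: Selenium dioxide allylic oxidation (ene reaction then [2,3]-sigmatropic shift) hydroxylates only the (E)-methyl of the trisubstituted alkene, and the borohydride quench returns over-oxidised enal 3 to 4.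

Step 3
Reactants: 4 (2E,6R)-8,8-dimethoxy-2,6-dimethyloct-2-en-1-ol
Product: 5 [(2R,3R)-3-[(3R)-5,5-dimethoxy-3-methylpentyl]-2-methyloxiran-2-yl]methanol
Conditions: Ti(OiPr)4 (10 mol %), D-(−)-diethyl tartrate (12 mol %), t-BuOOH, 4 Å MS, CH2Cl2, −20 °C
Reagents that add atoms: tert-butyl hydroperoxide, CC(C)(C)OO
Why: Sharpless asymmetric epoxidation with the D-(−)-tartrate catalyst delivers oxygen to one face of the (E)-allylic alcohol and sets the (2R,3R)-epoxide, whose quaternary carbon is the future C4 (reagent control).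

Step 4
Reactants: 5 [(2R,3R)-3-[(3R)-5,5-dimethoxy-3-methylpentyl]-2-methyloxiran-2-yl]methanol
Product: 6 (2S,3R)-3-[(3R)-5,5-dimethoxy-3-methylpentyl]-2-methyloxirane-2-carbaldehyde
Conditions: Dess–Martin periodinane, pyridine, CH2Cl2, 0 °C to rt
Reagents that add atoms: none
Why: Buffered Dess–Martin oxidation of the primary alcohol gives the α-quaternary epoxy aldehyde, which cannot epimerise.

Step 5
Reactants: 6 (2S,3R)-3-[(3R)-5,5-dimethoxy-3-methylpentyl]-2-methyloxirane-2-carbaldehyde; 7 allyl 4-methoxybenzyl ether, 1-methoxy-4-[(prop-2-en-1-yloxy)methyl]benzene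
Product: 12 (1R,2S)-1-[(2R,3R)-3-[(3R)-5,5-dimethoxy-3-methylpentyl]-2-methyloxiran-2-yl]-2-[(4-methoxyphenyl)methoxy]but-3-en-1-ol, via allyllithium 8 (not isolated), via lithium methoxyborate 9 (not isolated), via allylborane 10 (not isolated), via borinate ester 11 (not isolated)
Conditions: 7, s-BuLi, THF, −78 °C; (+)-Ipc2BOMe, −78 °C; BF3·OEt2, −78 °C; then 6, −78 °C; HOCH2CH2NH2, rt
Reagents that add atoms: none
Why: Brown γ-alkoxyallylboration through a chair Zimmerman–Traxler transition state: the (Z)-allylborane gives the syn C5–OH/C6–OPMB pair, the isopinocampheyl groups from (+)-Ipc2BOMe direct addition to the re face of the aldehyde (5R,6S in target labels), and this is matched to the intrinsic anti (Felkin–Anh) preference of the epoxy aldehyde.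

Step 6
Reactants: 12 (1R,2S)-1-[(2R,3R)-3-[(3R)-5,5-dimethoxy-3-methylpentyl]-2-methyloxiran-2-yl]-2-[(4-methoxyphenyl)methoxy]but-3-en-1-ol
Product: 13 (3S,4R,5S,9R)-11,11-dimethoxy-3-[(4-methoxyphenyl)methoxy]-5,9-dimethylundec-1-ene-4,5-diol
Conditions: LiAlH4, THF, 0 °C to rt; H2O/NaOH work-up
Reagents that add atoms: none
Why: SN2 hydride opening of the trisubstituted epoxide at its less substituted carbon (C3) leaves the C4–O bond intact, so the tertiary alcohol keeps the Sharpless-derived configuration (4S).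

Step 7
Reactants: 13 (3S,4R,5S,9R)-11,11-dimethoxy-3-[(4-methoxyphenyl)methoxy]-5,9-dimethylundec-1-ene-4,5-diol; 14 2-methylpropanoic anhydride
Product: 15 (3S,4R,5S,9R)-5-hydroxy-11,11-dimethoxy-3-[(4-methoxyphenyl)methoxy]-5,9-dimethylundec-1-en-4-yl 2-methylpropanoate
Conditions: 14, Et3N, 4-(dimethylamino)pyridine (10 mol %), CH2Cl2, 0 °C
Reagents that add atoms: none
Why: DMAP-catalysed acylation is selective for the secondary C5–OH over the tertiary C4–OH and installs the isobutyrate of the target at the only moment C5–OH is the sole reactive hydroxyl.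

Step 8
Reactants: 15 (3S,4R,5S,9R)-5-hydroxy-11,11-dimethoxy-3-[(4-methoxyphenyl)methoxy]-5,9-dimethylundec-1-en-4-yl 2-methylpropanoate
Product: 17 (3S,4R,5S,9R)-3,5-dihydroxy-5,9-dimethyl-11-oxoundec-1-en-4-yl 2-methylpropanoate, via hydroxy acetal 16 (not isolated)
Conditions: DDQ (1.5 equiv), MeCN–H2O 9:1, 0 °C to rt
Reagents that add atoms: water, O
Why: Oxidative cleavage of the 4-methoxybenzyl ether by DDQ frees the C6 alcohol, and the wet DDQ/hydroquinone medium then hydrolyses the dimethyl acetal to the C8 aldehyde under near-neutral conditions that do not move the C5 ester.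

Step 9
Reactants: 17 (3S,4R,5S,9R)-3,5-dihydroxy-5,9-dimethyl-11-oxoundec-1-en-4-yl 2-methylpropanoate
Product: 18 (3S,4R,5S,9R,10S)-3,5-dihydroxy-5,9-dimethyl-11-oxo-10-[(2,2,6,6-tetramethylpiperidin-1-yl)oxy]undec-1-en-4-yl 2-methylpropanoate
Conditions: TEMPO (1.5 equiv), (5S)-5-benzyl-2,2,3-trimethylimidazolidin-4-one trifluoroacetate (20 mol %), CuCl2·2H2O (10 mol %), air, acetone, 0 °C
Reagents that add atoms: TEMPO (2,2,6,6-tetramethylpiperidin-1-oxyl), CC1(C)CCCC(C)(C)N1[O]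
Why: Enamine organocatalysis (α-oxyamination): the (E)-enamine is trapped by the copper–TEMPO oxidant on the face away from the benzyl group, which sets the temporary 9S centre as a robust O-alkyl hydroxylamine chosen so that Felkin–Anh addition in step 12 gives 8R.

Step 10
Reactants: 18 (3S,4R,5S,9R,10S)-3,5-dihydroxy-5,9-dimethyl-11-oxo-10-[(2,2,6,6-tetramethylpiperidin-1-yl)oxy]undec-1-en-4-yl 2-methylpropanoate; 19 2-(bromomethyl)prop-2-enoic acid
Product: 21 (3S,4R,5S,9R,10S)-5-hydroxy-5,9-dimethyl-4-[(2-methylpropanoyl)oxy]-11-oxo-10-[(2,2,6,6-tetramethylpiperidin-1-yl)oxy]undec-1-en-3-yl 2-(bromomethyl)prop-2-enoate, via O-acylisourea 20 (not isolated)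
Conditions: 19, DCC, 4-(dimethylamino)pyridine (5 mol %), CH2Cl2, −20 to 0 °C
Reagents that add atoms: none
Why: Steglich esterification acylates the secondary allylic C6–OH (the tertiary C4–OH is inert) and brings in C11–C13 as an allylic bromide.

Step 11
Reactants: 21 (3S,4R,5S,9R,10S)-5-hydroxy-5,9-dimethyl-4-[(2-methylpropanoyl)oxy]-11-oxo-10-[(2,2,6,6-tetramethylpiperidin-1-yl)oxy]undec-1-en-3-yl 2-(bromomethyl)prop-2-enoate
Product: 22 (1R,2S,6R,7S)-1-[(2S)-4-(bromomethyl)-5-oxo-2,5-dihydrofuran-2-yl]-2-hydroxy-2,6-dimethyl-8-oxo-7-[(2,2,6,6-tetramethylpiperidin-1-yl)oxy]octyl 2-methylpropanoate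
Conditions: [1,3-bis(2,4,6-trimethylphenyl)imidazolidin-2-ylidene]dichloro(2-isopropoxybenzylidene)ruthenium (second-generation Hoveyda–Grubbs catalyst, 10 mol %), toluene (5 mM), 80 °C, Ar sparge
Reagents that add atoms: none
Why: Ring-closing metathesis between the vinyl group and the acrylate forms the butenolide C7=C11 bond with loss of ethylene, and no stereocentre is touched.

Step 12
Reactants: 22 (1R,2S,6R,7S)-1-[(2S)-4-(bromomethyl)-5-oxo-2,5-dihydrofuran-2-yl]-2-hydroxy-2,6-dimethyl-8-oxo-7-[(2,2,6,6-tetramethylpiperidin-1-yl)oxy]octyl 2-methylpropanoate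
Product: 24 (3aR,4R,5S,6R,10S,11R,11aS)-4,10-dihydroxy-6,10-dimethyl-3-methylidene-2-oxo-5-[(2,2,6,6-tetramethylpiperidin-1-yl)oxy]dodecahydrocyclodeca[b]furan-11-yl 2-methylpropanoate, via allylchromium dichloride 23 (not isolated)
Conditions: CrCl2 (8 equiv), THF, rt, slow addition of 22 (final 2 mM); then H2O
Reagents that add atoms: none
Why: Intramolecular Barbier (Nozaki–Hiyama–Kishi) allylation: the allylchromium adds through C7 (SE2′) to the C8 aldehyde in a chair Zimmerman–Traxler transition state, attack anti to the C6 side chain gives the trans-lactone (H-6/H-7 trans), the ring-locked E-type allyl geometry places C8–OH syn to C11 (8R), and the 9S alkoxyamine reinforces this by Felkin–Anh control.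

Step 13
Reactants: 24 (3aR,4R,5S,6R,10S,11R,11aS)-4,10-dihydroxy-6,10-dimethyl-3-methylidene-2-oxo-5-[(2,2,6,6-tetramethylpiperidin-1-yl)oxy]dodecahydrocyclodeca[b]furan-11-yl 2-methylpropanoate; 25 (2R)-2-methylbutanoic acid
Product: 27 (3aS,4R,5S,6R,10S,11R,11aS)-10-hydroxy-6,10-dimethyl-3-methylidene-11-[(2-methylpropanoyl)oxy]-2-oxo-5-[(2,2,6,6-tetramethylpiperidin-1-yl)oxy]dodecahydrocyclodeca[b]furan-4-yl (2R)-2-methylbutanoate, via O-acylisourea 26 (not isolated)
Conditions: 25, DCC, 4-(dimethylamino)pyridine (0.3 equiv), CH2Cl2, 0 °C to rt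
Reagents that add atoms: none
Why: Steglich esterification of the only secondary alcohol (C8–OH) with the enantiopure acid does not racemise the acid α-centre, leaves the tertiary C4–OH alone, and locks the lactone on C6 before the ketone is made.

Step 14
Reactants: 27 (3aS,4R,5S,6R,10S,11R,11aS)-10-hydroxy-6,10-dimethyl-3-methylidene-11-[(2-methylpropanoyl)oxy]-2-oxo-5-[(2,2,6,6-tetramethylpiperidin-1-yl)oxy]dodecahydrocyclodeca[b]furan-4-yl (2R)-2-methylbutanoate
Product: 29 (3aS,4R,6R,10S,11R,11aS)-10-hydroxy-6,10-dimethyl-3-methylidene-11-[(2-methylpropanoyl)oxy]-2,5-dioxododecahydrocyclodeca[b]furan-4-yl (2R)-2-methylbutanoate (CNP0071420.1), via N-oxide 28 (not isolated)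
Conditions: 3-chloroperoxybenzoic acid (mCPBA, 1.6 equiv), CH2Cl2, 0 °C to rt
Reagents that add atoms: none
Why: Peracid N-oxidation of the alkoxyamine followed by Cope-type elimination of the C9 hydrogen gives the C9 ketone under non-basic conditions, so the flanking C8 and C10 stereocentres are not epimerised and the electron-poor methylene lactone is not epoxidised.

## Compound list

1 | (R)-citronellal, (3R)-3,7-dimethyloct-6-enal | CC(C)=CCC[C@@H](C)CC=O | starting material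
2 | (6R)-8,8-dimethoxy-2,6-dimethyloct-2-ene | CC(C)=CCC[C@@H](C)CC(OC)OC | intermediate
3 | (2E,6R)-8,8-dimethoxy-2,6-dimethyloct-2-enal | O=C/C(C)=C/CC[C@@H](C)CC(OC)OC | intermediate (not isolated)
4 | (2E,6R)-8,8-dimethoxy-2,6-dimethyloct-2-en-1-ol | OC/C(C)=C/CC[C@@H](C)CC(OC)OC | intermediate
5 | [(2R,3R)-3-[(3R)-5,5-dimethoxy-3-methylpentyl]-2-methyloxiran-2-yl]methanol | OC[C@@]1(C)O[C@@H]1CC[C@@H](C)CC(OC)OC | intermediate
6 | (2S,3R)-3-[(3R)-5,5-dimethoxy-3-methylpentyl]-2-methyloxirane-2-carbaldehyde | O=C[C@@]1(C)O[C@@H]1CC[C@@H](C)CC(OC)OC | intermediate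
7 | allyl 4-methoxybenzyl ether, 1-methoxy-4-[(prop-2-en-1-yloxy)methyl]benzene | C=CCOCc1ccc(OC)cc1 | starting material
8 | [(Z)-3-[(4-methoxyphenyl)methoxy]prop-2-en-1-yl]lithium | [Li]C/C=C\OCc1ccc(OC)cc1 | intermediate (not isolated)
9 | lithium [(Z)-3-[(4-methoxyphenyl)methoxy]prop-2-en-1-yl](methoxy)bis[(1S,2R,3S,5S)-2,6,6-trimethylbicyclo[3.1.1]heptan-3-yl]borate | [Li+].CO[B-](C/C=C\OCc1ccc(OC)cc1)([C@H]2C[C@H]3C[C@@H]([C@@H]2C)C3(C)C)[C@H]4C[C@H]5C[C@@H]([C@@H]4C)C5(C)C | intermediate (not isolated)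
10 | [(Z)-3-[(4-methoxyphenyl)methoxy]prop-2-en-1-yl]bis[(1S,2R,3S,5S)-2,6,6-trimethylbicyclo[3.1.1]heptan-3-yl]borane | COc1ccc(CO/C=C\CB([C@H]2C[C@H]3C[C@@H]([C@@H]2C)C3(C)C)[C@H]4C[C@H]5C[C@@H]([C@@H]4C)C5(C)C)cc1 | intermediate (not isolated)
11 | bis[(1S,2R,3S,5S)-isopinocampheyl]borinic ester of the C5 hydroxyl of 12 | C=C[C@H](OCc1ccc(OC)cc1)[C@@H](OB([C@H]3C[C@H]4C[C@@H]([C@@H]3C)C4(C)C)[C@H]5C[C@H]6C[C@@H]([C@@H]5C)C6(C)C)[C@@]2(C)O[C@@H]2CC[C@@H](C)CC(OC)OC | intermediate (not isolated)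
12 | (1R,2S)-1-[(2R,3R)-3-[(3R)-5,5-dimethoxy-3-methylpentyl]-2-methyloxiran-2-yl]-2-[(4-methoxyphenyl)methoxy]but-3-en-1-ol | C=C[C@H](OCc1ccc(OC)cc1)[C@@H](O)[C@@]2(C)O[C@@H]2CC[C@@H](C)CC(OC)OC | intermediate
13 | (3S,4R,5S,9R)-11,11-dimethoxy-3-[(4-methoxyphenyl)methoxy]-5,9-dimethylundec-1-ene-4,5-diol | C=C[C@H](OCc1ccc(OC)cc1)[C@@H](O)[C@@](C)(O)CCC[C@@H](C)CC(OC)OC | intermediate
14 | 2-methylpropanoic anhydride (isobutyric anhydride) | CC(C)C(=O)OC(=O)C(C)C | starting material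
15 | (3S,4R,5S,9R)-5-hydroxy-11,11-dimethoxy-3-[(4-methoxyphenyl)methoxy]-5,9-dimethylundec-1-en-4-yl 2-methylpropanoate | C=C[C@H](OCc1ccc(OC)cc1)[C@@H](OC(=O)C(C)C)[C@@](C)(O)CCC[C@@H](C)CC(OC)OC | intermediate
16 | (3S,4R,5S,9R)-3,5-dihydroxy-11,11-dimethoxy-5,9-dimethylundec-1-en-4-yl 2-methylpropanoate | C=C[C@H](O)[C@@H](OC(=O)C(C)C)[C@@](C)(O)CCC[C@@H](C)CC(OC)OC | intermediate (not isolated)
17 | (3S,4R,5S,9R)-3,5-dihydroxy-5,9-dimethyl-11-oxoundec-1-en-4-yl 2-methylpropanoate | C=C[C@H](O)[C@@H](OC(=O)C(C)C)[C@@](C)(O)CCC[C@@H](C)CC=O | intermediate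
18 | (3S,4R,5S,9R,10S)-3,5-dihydroxy-5,9-dimethyl-11-oxo-10-[(2,2,6,6-tetramethylpiperidin-1-yl)oxy]undec-1-en-4-yl 2-methylpropanoate | C=C[C@H](O)[C@@H](OC(=O)C(C)C)[C@@](C)(O)CCC[C@@H](C)[C@H](ON1C(C)(C)CCCC1(C)C)C=O | intermediate
19 | 2-(bromomethyl)prop-2-enoic acid | C=C(CBr)C(=O)O | starting material
20 | O-[2-(bromomethyl)prop-2-enoyl]-N,N'-dicyclohexylisourea | C=C(CBr)C(=O)OC(=NC1CCCCC1)NC1CCCCC1 | intermediate (not isolated)
21 | (3S,4R,5S,9R,10S)-5-hydroxy-5,9-dimethyl-4-[(2-methylpropanoyl)oxy]-11-oxo-10-[(2,2,6,6-tetramethylpiperidin-1-yl)oxy]undec-1-en-3-yl 2-(bromomethyl)prop-2-enoate | C=C[C@H](OC(=O)C(=C)CBr)[C@@H](OC(=O)C(C)C)[C@@](C)(O)CCC[C@@H](C)[C@H](ON1C(C)(C)CCCC1(C)C)C=O | intermediate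
22 | (1R,2S,6R,7S)-1-[(2S)-4-(bromomethyl)-5-oxo-2,5-dihydrofuran-2-yl]-2-hydroxy-2,6-dimethyl-8-oxo-7-[(2,2,6,6-tetramethylpiperidin-1-yl)oxy]octyl 2-methylpropanoate | O=C1O[C@@H](C=C1CBr)[C@@H](OC(=O)C(C)C)[C@@](C)(O)CCC[C@@H](C)[C@H](ON2C(C)(C)CCCC2(C)C)C=O | intermediate
23 | allylchromium dichloride (trivalent chromium) formed from 22 by replacing Br with CrCl2 | O=C1O[C@@H](C=C1C[Cr](Cl)Cl)[C@@H](OC(=O)C(C)C)[C@@](C)(O)CCC[C@@H](C)[C@H](ON2C(C)(C)CCCC2(C)C)C=O | intermediate (not isolated)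
24 | (3aR,4R,5S,6R,10S,11R,11aS)-4,10-dihydroxy-6,10-dimethyl-3-methylidene-2-oxo-5-[(2,2,6,6-tetramethylpiperidin-1-yl)oxy]dodecahydrocyclodeca[b]furan-11-yl 2-methylpropanoate | C=C1C(=O)O[C@H]2[C@H]1[C@@H](O)[C@@H](ON3C(C)(C)CCCC3(C)C)[C@H](C)CCC[C@](C)(O)[C@@H]2OC(=O)C(C)C | intermediate
25 | (2R)-2-methylbutanoic acid | CC[C@@H](C)C(=O)O | starting material
26 | O-[(2R)-2-methylbutanoyl]-N,N'-dicyclohexylisourea | CC[C@@H](C)C(=O)OC(=NC1CCCCC1)NC1CCCCC1 | intermediate (not isolated)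
27 | (3aS,4R,5S,6R,10S,11R,11aS)-10-hydroxy-6,10-dimethyl-3-methylidene-11-[(2-methylpropanoyl)oxy]-2-oxo-5-[(2,2,6,6-tetramethylpiperidin-1-yl)oxy]dodecahydrocyclodeca[b]furan-4-yl (2R)-2-methylbutanoate | C=C1C(=O)O[C@H]2[C@H]1[C@@H](OC(=O)[C@H](C)CC)[C@@H](ON3C(C)(C)CCCC3(C)C)[C@H](C)CCC[C@](C)(O)[C@@H]2OC(=O)C(C)C | intermediate
28 | piperidine N-oxide of 27 | C=C1C(=O)O[C@H]2[C@H]1[C@@H](OC(=O)[C@H](C)CC)[C@@H](O[N+]3([O-])C(C)(C)CCCC3(C)C)[C@H](C)CCC[C@](C)(O)[C@@H]2OC(=O)C(C)C | intermediate (not isolated)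
29 | (3aS,4R,6R,10S,11R,11aS)-10-hydroxy-6,10-dimethyl-3-methylidene-11-[(2-methylpropanoyl)oxy]-2,5-dioxododecahydrocyclodeca[b]furan-4-yl (2R)-2-methylbutanoate | C=C1C(=O)O[C@H]2[C@H]1[C@@H](OC(=O)[C@H](C)CC)C(=O)[C@H](C)CCC[C@](C)(O)[C@@H]2OC(=O)C(C)C | target

## Step count and risk

Total step count: 14.
Longest linear sequence: 14 steps (1 to 29).

Steps most likely to fail:

Step 12 (macrocyclic Barbier). The ten-membered ring must close at high dilution, and both new centres (C7, C8) depend on a chair transition state inside a forming macrocycle. The cis-lactone or the C8 epimer may compete. The fallback sets out from 22 and separates metalation from cyclisation. Borylation of the allylic bromide with bis(pinacolato)diboron and Pd2(dba)3 in THF gives the isolable allylboronate of 22 F1. Sc(OTf)3-catalysed intramolecular allylboration in dilute toluene then proceeds through a tight boron-centred chair to the pinacol boronic ester of the ring alcohol F2. Aqueous work-up comes back to the route at 24.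

Step 11 (ring-closing metathesis). A 1,1-disubstituted acrylate carrying an allylic bromide next to a branched carbon is a slow metathesis partner and can degrade the ruthenium carbene. The fallback sets out from 18 and keeps the bromide out of the metathesis. Steglich esterification of 18 with 2-[(tert-butyldimethylsilyloxy)methyl]prop-2-enoic acid gives the silyloxymethyl acrylate ester F3. Ring-closing metathesis with the same ruthenium catalyst gives the silyloxymethyl butenolide F4. HF·pyridine gives the hydroxymethyl butenolide F5. Corey–Kim bromination (N-bromosuccinimide, Me2S, CH2Cl2, −20 °C), which tolerates the aldehyde, comes back to the route at 22.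

Step 14 (peracid unveiling of the ketone). The Cope-type elimination may be slow at this hindered centre, and excess peracid can attack the new α-acyloxy ketone in a Baeyer–Villiger reaction. The fallback sets out from 27 and replaces the oxidative fragmentation by reduction then oxidation. Zn dust in AcOH/THF/H2O at 50 °C cleaves the N–O bond to the C9 alcohol F6. Dess–Martin periodinane in CH2Cl2 at 0 °C, used at once to forestall acyl migration, comes back to the route at 29.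

## Further compounds

F1 | step 12 | (1R,2S,6R,7S)-2-hydroxy-2,6-dimethyl-8-oxo-1-[(2S)-5-oxo-4-[(4,4,5,5-tetramethyl-1,3,2-dioxaborolan-2-yl)methyl]-2,5-dihydrofuran-2-yl]-7-[(2,2,6,6-tetramethylpiperidin-1-yl)oxy]octyl 2-methylpropanoate | O=C1O[C@@H](C=C1CB2OC(C)(C)C(C)(C)O2)[C@@H](OC(=O)C(C)C)[C@@](C)(O)CCC[C@@H](C)[C@H](ON3C(C)(C)CCCC3(C)C)C=O
F2 | step 12 | O-(4,4,5,5-tetramethyl-1,3,2-dioxaborolan-2-yl) ether of the C8 hydroxyl of 24 | C=C1C(=O)O[C@H]2[C@H]1[C@@H](OB4OC(C)(C)C(C)(C)O4)[C@@H](ON3C(C)(C)CCCC3(C)C)[C@H](C)CCC[C@](C)(O)[C@@H]2OC(=O)C(C)C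
F3 | step 11 | (3S,4R,5S,9R,10S)-5-hydroxy-5,9-dimethyl-4-[(2-methylpropanoyl)oxy]-11-oxo-10-[(2,2,6,6-tetramethylpiperidin-1-yl)oxy]undec-1-en-3-yl 2-[(tert-butyldimethylsilyloxy)methyl]prop-2-enoate | C=C[C@H](OC(=O)C(=C)CO[Si](C)(C)C(C)(C)C)[C@@H](OC(=O)C(C)C)[C@@](C)(O)CCC[C@@H](C)[C@H](ON1C(C)(C)CCCC1(C)C)C=O
F4 | step 11 | (1R,2S,6R,7S)-1-[(2S)-4-[(tert-butyldimethylsilyloxy)methyl]-5-oxo-2,5-dihydrofuran-2-yl]-2-hydroxy-2,6-dimethyl-8-oxo-7-[(2,2,6,6-tetramethylpiperidin-1-yl)oxy]octyl 2-methylpropanoate | O=C1O[C@@H](C=C1CO[Si](C)(C)C(C)(C)C)[C@@H](OC(=O)C(C)C)[C@@](C)(O)CCC[C@@H](C)[C@H](ON2C(C)(C)CCCC2(C)C)C=O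
F5 | step 11 | (1R,2S,6R,7S)-2-hydroxy-1-[(2S)-4-(hydroxymethyl)-5-oxo-2,5-dihydrofuran-2-yl]-2,6-dimethyl-8-oxo-7-[(2,2,6,6-tetramethylpiperidin-1-yl)oxy]octyl 2-methylpropanoate | O=C1O[C@@H](C=C1CO)[C@@H](OC(=O)C(C)C)[C@@](C)(O)CCC[C@@H](C)[C@H](ON2C(C)(C)CCCC2(C)C)C=O
F6 | step 14 | (3aR,4R,5S,6R,10S,11R,11aS)-5,10-dihydroxy-6,10-dimethyl-3-methylidene-11-[(2-methylpropanoyl)oxy]-2-oxododecahydrocyclodeca[b]furan-4-yl (2R)-2-methylbutanoate | C=C1C(=O)O[C@H]2[C@H]1[C@@H](OC(=O)[C@H](C)CC)[C@@H](O)[C@H](C)CCC[C@](C)(O)[C@@H]2OC(=O)C(C)C
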